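Slowness is what the south-west flask shows: after 8.00 h, quenched substrate reads 24% of the charge, while monomer in chains has read no higher than 2%, the size of the scatter of a reading.

- south-west: free monomer 0.10 M (fed, over 6.0 h); protic impurity 0.10 M; pre-initiator 2.5 mM; the very flask that is asked about, followed so far
- flask: free monomer 0.10 M (fed, over 6.0 h); protic impurity 0.100 M; pre-initiator 2.5 mM; time 40 h

south-west run (percent of the free monomer charged)

| time / h | quenched substrate / % | monomer in chains / % |
|---|---|---|
| 0.500 | 0 | 0 |
| 0.833 | 0 | 1 |
| 1.33 | 0 | 1 |
| 2.00 | 3 | 0 |
| 3.00 | 4 | 0 |
| 5.00 | 12 | 2 |
| 8.00 | 24 | 0 |

(each reading ± 2 percentage points)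

- percentages count the whole charge, also what has not yet gone in

* amount of quenched substrate in percent of the free monomer charged, at 8.0 h, 20 h and 40 h

The reckoning here asks where the south-west flask is heading, then how fast, and takes its settings in turn. The charge of protic impurity, 0.10 M, matches the 0.10 M of free monomer, so if the two react one to one, neither is the limiting reagent, and by hand, with chains set aside, quenched substrate heads for the whole charge as an equimolar second-order pair. The pre-initiator, at 2.5 mM, is 2.50% of that charge, and since chains have shown nothing beyond the scatter, it is left out of the hand reckoning. The pace of the pair is the quench time, defined as 1/(k·c), with k the second-order constant and c the charge: the time in which the pair, charged at once, would halve. The quenched fraction is then the clock time divided by the sum of clock time and quench time. The feed leaves the end state alone by hand, but monomer enters on average at mid-feed, so the clock starts 3.00 h late. The reading at 8.00 h, with 5.00 h on the clock, gives a quench time of 15.8 h, a value read from a reading and carrying its scatter. This time is longer than the late start, and it gives 51.8% at 20 h and 70.0% at 40 h.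

The forecast, holding that “both fall together by second-order decay”, gives 24%, 51% and 69%, slightly below this reckoning at the last time.

The south-west flask gives 28.3% at 8.0 h, 57.6% at 20 h and 74.2% at 40 h.

    free monomer + initiator → living end + monomer in chains (k = 0.240 M⁻¹ h⁻¹)
    free monomer + living end → monomer in chains + living end, rate k2*[living end]*[free monomer] (k = 6.70 M⁻¹ h⁻¹)
    pre-initiator → initiator (k = 0.0630 h⁻¹)
    protic impurity + free monomer → quenched substrate (k = 0.810 M⁻¹ h⁻¹)

Read backwards through the same rule, the 74.2% at 40 h makes the quench time 12.9 h, shorter than the 15.8 h reckoned beforehand. At 40 h the pseudo-first-order lifetime of free monomer is 47.9 h against protic impurity and 294 h against the living end, a shorter time for the impurity, while quenched substrate stands at 74.2% and monomer in chains at 2.80%.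

(The numbers in the tables are calculated with made-up constants, noise included.)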